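**Remark on the chemistry:** the target has no stereocentre and no stereogenic double bond, so its SMILES carries no stereodescriptor and no step has to set or protect configuration. Compounds 1, 2 and 4 are taken to be commercial.

**Route in one sentence:** the C3–C4 bond of the tetracosanoyl chain is made by anodic decarboxylative cross-coupling (mixed Kolbe electrolysis) of docosanoic acid with the mono-2-phenylethyl ester of succinic acid.

## Structural features

The target is an acyclic wax ester, C32H56O2. An unbranched, saturated C24 acyl chain (C1 the ester carbonyl, C2–C23 twenty-two methylenes, C24 the methyl group) is joined through the ester oxygen to an O–CH2–CH2 tether that ends at a monosubstituted benzene ring, the only ring. There is no stereocentre and no double-bond geometry. The ester is the only functional group: it is sensitive to hydroxide, alkoxide and organometallic nucleophiles, and the benzylic CH2 and the arene are the only sites open to strong oxidants. The real difficulty is the chain: twenty-three contiguous sp3 carbons without a handle, whose length must be fixed by construction, because homologues and branched isomers of a wax cannot in practice be separated from it. Any bond made inside the chain joins two unactivated primary sp3 carbons of like polarity. The key step exploits the C3–C4 σ bond: C1–C3 with the complete 2-phenylethyl ester map onto a succinic half ester, C4–C24 map onto the C21 alkyl residue of a bulk C22 fatty acid, and both carbons are generated as primary radicals by anodic loss of CO2 and joined.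

## Logic of the disconnections

**Disconnection of 7 into 3 and 4.** The bond cut is C3–C4 of the acyl chain of 7 (C1 = ester carbonyl). Both carbons are unactivated CH2 groups of like polarity, so the cut is homolytic. It gives the primary radicals 5 (C4–C24) and 6 (C1–C3 with the complete ester), and each is traced back to a carboxylic acid by adding CO2 in the backward sense, 5 to 4 and 6 to 3. The cut is placed two carbons from the carbonyl because there both fragments fall onto bulk materials of defined length, and the ester is already complete, so nothing remains to be done after the chain is joined. The gain is the whole difficulty of 7: a C24 wax ester becomes two native carboxylic acids with no halide, organometallic or activating group. The forward step must generate 5 and 6 together and at high concentration at one electrode, so that they combine faster than they are oxidised further. The arene and the ester of 3 must survive the anode, and the statistical nature of a radical–radical union must be handled by an excess of the cheaper partner 3.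

**Disconnection of 3 into 1 and 2.** The bond cut is the acyl C–O bond of the ester of 3; in the forward sense the O–H of 2 adds across one acyl–oxygen bond of the ring of 1. The ring of 1 ensures that opening delivers exactly one ester and one free acid, so the mono-ester needed by the key step is obtained without statistics or a protecting group. The gain is that 3 is reduced to two commodity chemicals in one addition without a by-product. The forward step must stop at the half ester, which is secured because no activating agent is present. Compound 3 must also be freed from neutral 2 and from any diacid, since both would interfere at the anode; extraction into aqueous base does this. Compounds 1, 2 and 4 are starting materials.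

## Other disconnections considered

**Alternative 1:** The cut is the acyl C1–O bond of the ester, the disconnection that comes to mind first. Forward, tetracosanoic acid A1 would be converted with oxalyl chloride into tetracosanoyl chloride A2, which would acylate 2 (pyridine, CH2Cl2) to give 7. The chosen plan is preferred on structural grounds. This route makes no carbon–carbon bond and buys the whole C24 chain in A1, a minor natural acid that is less abundant than 4 and tends to be accompanied by its C22 and C26 homologues, which would pass unchanged into the wax. Its one-sentence description is the one every chemist would write. The chosen plan reaches 7 in the same number of operations from bulk C22 and C4 acids and builds the chain itself.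

**Alternative 2:** The cut is C1–C2 together with C1–O, a three-component assembly. Forward, (Z)-tricos-9-ene A3 would undergo isomerising hydroalkoxycarbonylation with carbon monoxide and 2 under Pd(OAc)2, 1,2-bis(di-tert-butylphosphinomethyl)benzene and MeSO3H. A palladium hydride walks the double bond to either chain end, both ends being equivalent in outcome. Insertion of carbon monoxide gives the terminal tetracosanoyl[1,2-bis(di-tert-butylphosphinomethyl)benzene]palladium cation A4, and alcoholysis by 2 releases 7 in one step. The chosen plan is preferred on mechanistic grounds although it is one step longer. The hydride must migrate over eight or fourteen positions, and every internal acyl complex intercepted by 2 on the way gives a branched constitutional isomer of 7 with the same formula and almost the same polarity and crystallisation behaviour. The linear preference of this catalyst class is best secured with a small alcohol used as solvent, whereas 2 would be a larger, stoichiometric nucleophile in an inert medium, which slows the decisive alcoholysis. In the chosen plan constitutional isomers cannot arise, because the new bond forms only at the two carbons that carried CO2H, and no pressurised carbon monoxide is needed.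

**Alternative 3:** The cut is C10–C11, made as an alkene. Forward, undec-10-enoic acid A5 would be esterified with 2 to 2-phenylethyl undec-10-enoate A6. Cross-metathesis with pentadec-1-ene A7 (second-generation Grubbs catalyst) would give 2-phenylethyl (E)-tetracos-10-enoate A8 with its Z isomer, and hydrogenation (H2, Pd/C) would give 7. The chosen plan is preferred on step economy and mechanism. This route needs three steps against two. Two unbiased terminal alkenes couple as statistically as two radicals, so nothing is gained in selectivity. The alkene formed has no place in 7 and must be removed by a step that serves only as a correction. Ruthenium hydrides from catalyst decay can also move the double bonds before metathesis, which would give C23 and C25 homologues of A8 that cannot be removed from a wax.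

Key step: step 2

## Route

Step 1
Reactants: 1 succinic anhydride (oxolane-2,5-dione); 2 2-phenylethanol
Product: 3 4-oxo-4-(2-phenylethoxy)butanoic acid (mono-2-phenylethyl succinate)
Conditions: 2 (1.05 equiv), DMAP (5 mol %), toluene, 100 °C; extraction into aq. NaHCO3, then aq. HCl to pH 2, EtOAc
Reagents that add atoms: none
Why: Ring opening of a cyclic anhydride by a primary alcohol (DMAP-catalysed acyl transfer) is an addition in which every atom of 1 and 2 ends in 3; the ring guarantees one ester and one free acid, because the liberated CO2H cannot be esterified without an activating agent, and the base extraction separates 3 from neutral 2.

Step 2
Reactants: 3 4-oxo-4-(2-phenylethoxy)butanoic acid; 4 docosanoic acid (behenic acid)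
Product: 7 2-phenylethyl tetracosanoate, via henicosyl radical 5 (not isolated), via 3-oxo-3-(2-phenylethoxy)propyl radical 6 (not isolated)
Conditions: 3 (3 equiv), 4 (1 equiv), KOH (5 mol % of total acid), MeOH, 45–50 °C, undivided cell, smooth Pt anode, Pt cathode, constant current ca. 0.25 A cm−2, stopped while the electrolyte is still faintly acidic
Reagents that add atoms: none
Why: This is a mixed Kolbe electrolysis in its half-ester form (Brown–Walker electrolysis), the closest known reaction type being the anodic cross-coupling of a fatty acid with an alkyl hydrogen alkanedioate. The carboxylates of 3 and 4 are each discharged by one electron at the platinum anode, the acyloxyl radicals lose CO2 at once, and the primary radicals 5 and 6, formed side by side at high density in the carboxylate layer on the electrode, combine to give the C3–C4 bond of 7 while protons are reduced to H2 at the cathode. No ring is closed and no stereocentre is formed, so neither a mode of closure nor a controlling element arises. The step needs chemoselectivity for the one-electron path over further oxidation to carbocations: both radicals are primary and unbranched, and 6 carries the ester carbonyl β to the radical carbon, which makes its oxidation harder still. The arene and the ester must also survive: the ring is an unactivated monoalkylbenzene remote from the carboxylate head group that binds to the anode, and with only 5 % of the acid neutralised no methoxide exists in the bulk to transesterify the 2-phenylethyl ester. Cross- against homo-coupling is statistical, so the cheap partner 3 is used in threefold excess to channel nearly all of 5 into 7. The two symmetrical dimers that accompany 7 carry two ester groups or none, so they differ sharply from 7 in polarity and should be removed by chromatography on silica and crystallisation.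

## Compound list

1 | succinic anhydride (oxolane-2,5-dione) | O=C1CCC(=O)O1 | starting material
2 | 2-phenylethanol | OCCc1ccccc1 | starting material
3 | 4-oxo-4-(2-phenylethoxy)butanoic acid | OC(=O)CCC(=O)OCCc1ccccc1 | intermediate
4 | docosanoic acid | CCCCCCCCCCCCCCCCCCCCCC(=O)O | starting material
5 | henicosyl radical | CCCCCCCCCCCCCCCCCCCC[CH2] | intermediate
6 | 3-oxo-3-(2-phenylethoxy)propyl radical | [CH2]CC(=O)OCCc1ccccc1 | intermediate
7 | 2-phenylethyl tetracosanoate | CCCCCCCCCCCCCCCCCCCCCCCC(=O)OCCc1ccccc1 | target

## Step count and risk assessment

Total step count: 2. Longest linear sequence: 2 steps (1 and 2 to 3, then 3 and 4 to 7). The route has only two steps, so both are assessed, the key step first.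

**Step 2 (key step).** The most likely failures are these:
- statistical self-coupling of each radical, which lowers the share of the cross-coupled ester;
- further one-electron oxidation of the radicals to carbocations (the non-Kolbe, Hofer–Moest path), once the separating wax coats the anode and the local current density falls;
- anodic attack on the arene or the benzylic position;
- methanolysis of the ester near the cathode late in the run, if the acid is allowed to be consumed completely.

The fallback sets out from 4 and 2 and returns to the route at 7. Compound 4 would be condensed with N-hydroxyphthalimide (N,N'-diisopropylcarbodiimide, DMAP cat., CH2Cl2) to the redox-active ester 1,3-dioxoisoindolin-2-yl docosanoate F1. Compound 2 would be esterified with acrylic acid (TsOH cat., toluene, water separator, radical inhibitor) to 2-phenylethyl prop-2-enoate F2. Irradiation of F1 with F2 (1.5 equiv) in the presence of Ru(bpy)3Cl2 (1 mol %), Hantzsch ester and iPr2NEt in CH2Cl2 under blue light should give 7 by a decarboxylative Giese addition. Single-electron reduction of F1 releases phthalimide, CO2 and radical 5, a nucleophilic primary radical that adds to the electron-poor terminus of F2, and the resulting α-ester radical takes a hydrogen atom from the Hantzsch ester. The same C3–C4 bond is made, but by a polarity-matched radical–alkene addition in place of a radical–radical union, so neither a statistical partner nor an electrode surface is involved.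

**Step 1.** The most likely failures are these:
- incomplete ring opening, or hydrolysis of the anhydride by adventitious water, so that diacid and unreacted alcohol are carried into the electrolysis, where the first is consumed unproductively and the second is oxidised;
- slow esterification of the free acid by the excess alcohol on prolonged heating.

The fallback sets out from 2 and returns to the route at 3. Compound 2 would be coupled with commercial 4-tert-butoxy-4-oxobutanoic acid (N,N'-diisopropylcarbodiimide, DMAP cat., CH2Cl2) to the mixed diester tert-butyl 2-phenylethyl butanedioate F3, a neutral compound that can be purified by chromatography. CF3CO2H in CH2Cl2 should then remove the tert-butyl group as 2-methylpropene by acid-catalysed alkyl–oxygen cleavage, which leaves the primary 2-phenylethyl ester untouched, and deliver 3. Here the mono-ester is secured by two different ester groups and not by the opening of a ring.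

## Further compounds

F1 | step 2 | 1,3-dioxoisoindolin-2-yl docosanoate | CCCCCCCCCCCCCCCCCCCCCC(=O)ON1C(=O)c2ccccc2C1=O
F2 | step 2 | 2-phenylethyl prop-2-enoate | C=CC(=O)OCCc1ccccc1
F3 | step 1 | tert-butyl 2-phenylethyl butanedioate | CC(C)(C)OC(=O)CCC(=O)OCCc1ccccc1
A1 | alternative 1 | tetracosanoic acid | CCCCCCCCCCCCCCCCCCCCCCCC(=O)O
A2 | alternative 1 | tetracosanoyl chloride | CCCCCCCCCCCCCCCCCCCCCCCC(=O)Cl
A3 | alternative 2 | (Z)-tricos-9-ene | CCCCCCCC/C=C\CCCCCCCCCCCCC
A4 | alternative 2 | tetracosanoyl[1,2-bis(di-tert-butylphosphinomethyl)benzene]palladium cation | CCCCCCCCCCCCCCCCCCCCCCCC(=O)[Pd-]1[P+](C(C)(C)C)(C(C)(C)C)Cc2ccccc2C[P+]1(C(C)(C)C)C(C)(C)C
A5 | alternative 3 | undec-10-enoic acid | C=CCCCCCCCCC(=O)O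
A6 | alternative 3 | 2-phenylethyl undec-10-enoate | C=CCCCCCCCCC(=O)OCCc1ccccc1
A7 | alternative 3 | pentadec-1-ene | C=CCCCCCCCCCCCCC
A8 | alternative 3 | 2-phenylethyl (E)-tetracos-10-enoate | CCCCCCCCCCCCC/C=C/CCCCCCCCC(=O)OCCc1ccccc1
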